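The solid substrate goes into a closed, stirred, isothermal flask undissolved, and the target appears after a lag.

| flask | solid substrate | remark | time |
|---|---|---|---|
| beta | 0.0076 M | run made earlier |  |
| alpha | 0.074 M | run made earlier |  |
| north-east | 0.040 M |  | 80 min |
| north-west | 0.012 M |  | 80 min |
| south-west | 0.010 M |  | 80 min |
| south-east | 0.0060 M |  | 80 min |
| south | 0.020 M |  | 80 min |
| east | 0.060 M |  | 80 min |

| run | time / min | target / % |
|---|---|---|
| beta | 3.00 | 0 |
| beta | 8.00 | 0 |
| beta | 15.0 | 5.1 |
| beta | 40.0 | 32.8 |
| alpha | 10.0 | 0 |
| alpha | 20.0 | 0.1 |
| alpha | 30.0 | 1.1 |
| alpha | 40.0 | 4.7 |

(standard deviation of a reading: 1 percentage point)

- in percentages every species weighs as the solid substrate in it: one target counts as two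
- as a solid, counted per litre of solution: solid substrate
- the numbers in the tables scatter by 1 percentage point (one standard deviation)
- at the start none of the solid substrate is in solution
- what has only dissolved of solid substrate counts as not reacted

- the flasks put in order of amount of target, in percent of the solid substrate charged, best first, at 80 min (north-east / north-west / south-west / south-east / south / east)
- the amount of target, in percent of the solid substrate charged of the flask you put first, at 80 min
- the amount of target, in percent of the solid substrate charged of the flask you put last, at 80 min

One thing looks contradictory: alpha holds ten times the solid substrate of beta, yet at 40.0 min it shows 4.7% target against 32.8% in beta. Percent hides the amount. Multiplied by the charge, the readings give 2c(target), the solid substrate held in target, as 3.48 mM in alpha and 2.49 mM in beta, a ratio of 1.40, so these two readings per litre stand closer together than the two charges.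

Beta's last two readings give a rise of 0.0842 mM min⁻¹. This output rate, the rise of 2c(target) per minute, is taken as zero-order in the charge, and the line extrapolates back to a lag of 10.4 min. Output rate times the time past the lag, divided by the charge, is the fraction made, and the fraction left is one minus that. For alpha at 40.0 min this gives 3.37%, which is 1.3 percentage points from the reading, whose scatter is 1 point.

At 80 min the reckoning puts the fraction made at 9.77% in east and 97.7% in south-east, before any loss of target, so the fraction left is 90.2% of the charge in east and 2.30% in south-east. With the output rate held the same across the flasks, the reckoned fraction made rises as the charge falls, so the reckoned order runs from south-east, the smallest charge, to east, the largest. The forecast gives the same order, south-east > south-west > north-west > south > north-east > east, but with 72% first and 45% last, holding that “the percent yield at a given time falls as loading rises”. The flasks give south-east > south-west > north-west > south > north-east > east, with 62.0% in south-east and 8.09% in east.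

    2 starting material → target (k = 0.360 M⁻¹ s⁻¹)
    solid substrate ⇌ starting material, rate k2*(cs2 - [starting material]) while solid is left; crystals form when [starting material] > cs2 (solubility = 8.10 mM, k = 2.50 × 10⁻⁴ s⁻¹)
    target → over-reaction product (k = 1.60 × 10⁻⁴ s⁻¹)

In east, the reckoned 9.77% compares with 11.0% of target and over-reaction product together. In south-east, the reckoned 97.7% compares with 89.5% of the two together, of which over-reaction product is 27.5%. The neighbour is east read at 5.0 h, and there the same reckoning gives 40.6%. That flask holds 50.2% solid substrate and 31.2% over-reaction product, which with its target makes 47.3%, and the target itself stands at 16.1%.

The runs come from a simulation for substances that don't exist, noise included.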